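Counting lifetimes of free monomer is the easy step, so I begin there, with these flasks and this question.

| flask | free monomer | initiator | remark | time |
|---|---|---|---|---|
| midnight | 17 mM | 0.2 mol% | run made earlier |  |
| dusk | 26 mM | 0.2 mol% | run made earlier |  |
| dawn | 12 mM | 0.4 mol% | run made earlier |  |
| blue | 12 mM | 0.2 mol% |  | 8.0 h |
| teal | 12 mM | 0.2 mol% |  | 30 h |

| run | time / h | monomer in chains / % | free monomer / % |
|---|---|---|---|
| midnight | 0.500 | 32.4 | 67.7 |
| midnight | 1.33 | 63.0 | 35.8 |
| midnight | 3.00 | 90.0 | 10.6 |
| midnight | 6.00 | 98.1 | 0.8 |
| dusk | 0.833 | 55.1 | 45.1 |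
| dusk | 2.50 | 90.3 | 9.7 |
| dusk | 4.00 | 96.1 | 2.2 |
| dusk | 6.00 | 98.2 | 0.2 |
| dawn | 1.50 | 74.1 | 25.8 |
| dawn | 3.00 | 93.2 | 6.1 |
| dawn | 5.00 | 98.7 | 0.7 |
| dawn | 6.00 | 98.8 | 0.7 |

(readings scatter by 0.5 percentage points)

- the average divides the monomer in chains by the number of chains, living and dead together; two radicals that join make one chain
- the earlier runs do not show the number of chains; that part of a forecast is a guess

- which of the two ends with the longer chains by the average number of monomer units in a chain (living and dead chains, two that joined counted as one) ("neither" if they lie within 10 %) (blue / teal / neither)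
- average number of monomer units in a chain (living and dead chains, two that joined counted as one) at the end, blue
- average number of monomer units in a chain (living and dead chains, two that joined counted as one) at the end, teal

Free monomer falls on a straight line in its logarithm, so I read a pseudo-first-order constant k from two readings in the midnight run and two in the dusk run. Midnight gives 0.742 h⁻¹ and dusk gives 0.922 h⁻¹. Their ratio, 1.24, matches the square root of their initiator concentrations, 1.24, so I scale midnight to the charge that blue and teal share. From k I take the lifetime of free monomer, τ = 1/k, the time in which it falls by a factor e: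

k = 0.623 h⁻¹

τ = 1.60 h

blue: 4.99 lifetimes, free monomer left 0.684 %

teal: 18.7 lifetimes

average ≈ 1/loading = 500

That last line is my weak link, a guess of one chain per initiator charged. Conversion barely parts the flasks, so I commit to that length for both, and to neither being longer.

The forecast gives 495 for blue, 505 for teal and neither, and says: “Chain number is not measured, so this part is a guess.”

The flasks give 2800 for blue and 1540 for teal, so blue is longer.

    initiator → 2 initiating radical (k = 0.0240 h⁻¹)
    free monomer + initiating radical → growing radical + monomer in chains (k = 8.70 × 10⁶ L mol⁻¹ s⁻¹)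
    free monomer + growing radical → monomer in chains + growing radical, rate k3*[growing radical]*[free monomer] (k = 3.70 × 10⁵ L mol⁻¹ s⁻¹)
    2 growing radical → dead chain (k = 6.80 × 10⁸ L mol⁻¹ s⁻¹)
    monomer in chains → over-reaction product (k = 0.00210 h⁻¹)

In blue at 8.00 h, 0.00419 mM of initiator has broken and 0.00419 mM of dead chain stands, so I reforge the link as one chain per initiator broken while free monomer lasts. Teal stands at 0.00726 mM of dead chain at 15.0 h, which is 9.35 lifetimes, and still at 0.00733 mM at 30.0 h, when monomer in chains is down to 94.2 % and over-reaction product is up to 5.79 %. A neighbour of teal with 20 mM of free monomer has τ = 1.24 h, so that count of lifetimes lasts 11.6 h and breaks 0.00973 mM of initiator; at 30.0 h this neighbour stands at 0.00988 mM of dead chain and a length of 1900.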